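**Assumption:** atoms are labelled with germacrane-type locants read from the target SMILES (lactone O on C6, ring-fusion C7, angelate on C8, epoxide C1–C10, triol C3/C4/C15, methylidene-lactone carbons C11–C13); unnumbered reagents, catalysts and solvents are commercial.

## Retrosynthetic overview

1. Target ⇐ last-step C3–OH-directed epoxidation of the (Z)-C1=C10 cyclodecene triol ⇐ desilylation ⇐ Z-selective RCM (10-membered ring).
2. RCM triene ⇐ Mitsunobu angeloylation with inversion at C8 ⇐ intermolecular Zn Barbier allylation of 3-methylbut-3-enal with a 3-(bromomethyl)butenolide (key C7–C8 bond; sets C7 and C8, unmasks the methylidene lactone).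
3. Bromomethyl butenolide ⇐ Pd carbonylative lactonisation of a (Z)-iodoallylic alcohol ⇐ directed hydroalumination/iodination ⇐ Noyori reduction of an ynone (C6).
4. C3/C4/C15 triol ⇐ Brown allylation of an α-methylene aldehyde (C3), matched Sharpless epoxidation (C4), Ti-mediated benzoate opening (C15).
5. Ring order: butenolide (5-membered lactone) → 10-membered carbocycle → oxirane.

## Route

Step 1
Reactants: 1 prop-2-yn-1-ol; 2 4-methoxybenzyl chloride
Product: 3 1-methoxy-4-[(prop-2-yn-1-yloxy)methyl]benzene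
Conditions: NaH, Bu4NI (cat.), THF/DMF, 0 °C to rt
Reagents that add atoms: none
Why: Williamson etherification of the alkoxide masks the future C13 oxygen as a DDQ-labile PMB ether.

Step 2
Reactants: 4 pent-4-enoyl chloride; 5 N,O-dimethylhydroxylamine hydrochloride
Product: 6 N-methoxy-N-methylpent-4-enamide
Conditions: Et3N (2.2 equiv), CH2Cl2, 0 °C to rt
Reagents that add atoms: none
Why: N-acylation gives the Weinreb amide, which stops at the ketone stage on acetylide addition.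

Step 3
Reactants: 3 1-methoxy-4-[(prop-2-yn-1-yloxy)methyl]benzene; 6 N-methoxy-N-methylpent-4-enamide
Product: 8 1-[(4-methoxybenzyl)oxy]oct-7-en-2-yn-4-one, via lithium acetylide 7 (not isolated)
Conditions: n-BuLi, THF, −78 °C; then 6, −78 to 0 °C; aq. NH4Cl
Reagents that add atoms: none
Why: Weinreb ketone synthesis, in which the chelated tetrahedral adduct collapses only on work-up, gives the ynone holding C13, C11, C7, C6, C5, C4 and the latent C3.

Step 4
Reactants: 8 1-[(4-methoxybenzyl)oxy]oct-7-en-2-yn-4-one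
Product: 9 (4R)-1-[(4-methoxybenzyl)oxy]oct-7-en-2-yn-4-ol
Conditions: RuCl(p-cymene)[(R,R)-TsDPEN] (2 mol%), KOH (2 mol%), i-PrOH, 25 °C
Reagents that add atoms: none
Why: Noyori–Ikariya asymmetric transfer hydrogenation of an alkynyl ketone, where the (R,R)-ligand delivers hydride to the face giving the (R)-carbinol (C6), the alkynyl group taking the role of the aryl group of aryl ketones.

Step 5
Reactants: 9 (4R)-1-[(4-methoxybenzyl)oxy]oct-7-en-2-yn-4-ol
Product: 10 (4R)-1-[(4-methoxybenzyl)oxy]oct-7-en-2-yn-4-yl pivalate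
Conditions: PivCl, pyridine, DMAP (cat.), CH2Cl2, 0 °C to rt
Reagents that add atoms: pivaloyl chloride, CC(C)(C)C(Cl)=O
Why: Acylation gives a pivalate that survives the coming oxidative, Lewis-acidic and mildly basic steps yet is removed by i-Bu2AlH in the presence of silyl and PMB ethers.

Step 6
Reactants: 10 (4R)-1-[(4-methoxybenzyl)oxy]oct-7-en-2-yn-4-yl pivalate
Product: 12 (4R)-1-[(4-methoxybenzyl)oxy]-7-oxohept-2-yn-4-yl pivalate, via vicinal diol 11 (not isolated)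
Conditions: OsO4 (2 mol%), NaIO4 (4 equiv), 2,6-lutidine, dioxane/H2O 3:1, rt
Reagents that add atoms: osmium tetroxide, O=[Os](=O)(=O)=O; sodium periodate, [Na+].[O-]I(=O)(=O)=O
Why: Lemieux–Johnson cleavage of the terminal alkene (the alkyne is inert to OsO4 under these conditions) reveals the C3 aldehyde.

Step 7
Reactants: 12 (4R)-1-[(4-methoxybenzyl)oxy]-7-oxohept-2-yn-4-yl pivalate
Product: 13 (4R)-1-[(4-methoxybenzyl)oxy]-6-methylidene-7-oxohept-2-yn-4-yl pivalate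
Conditions: aq. CH2O (37%), pyrrolidine (10 mol%), propionic acid (10 mol%), i-PrOH, 45 °C
Reagents that add atoms: formaldehyde, C=O
Why: Amine-catalysed Mannich-type α-methylenation of the aldehyde installs C15 as the 2-methylene group.

Step 8
Reactants: 13 (4R)-1-[(4-methoxybenzyl)oxy]-6-methylidene-7-oxohept-2-yn-4-yl pivalate
Product: 15 (4R,7S)-7-hydroxy-1-[(4-methoxybenzyl)oxy]-6-methylidenedec-9-en-2-yn-4-yl pivalate, via borinate ester 14 (not isolated)
Conditions: (−)-Ipc2BOMe [from (+)-α-pinene], CH2=CHCH2MgBr, Et2O, 0 °C to rt; then 13, −78 °C; NaOH, H2O2, 0 °C to rt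
Reagents that add atoms: allylmagnesium bromide, C=CC[Mg]Br
Why: Brown allylation through a chair six-membered transition state, in which the (+)-α-pinene-derived allylborane attacks the si face of the enal, sets (S)-C3 under reagent control.

Step 9
Reactants: 15 (4R,7S)-7-hydroxy-1-[(4-methoxybenzyl)oxy]-6-methylidenedec-9-en-2-yn-4-yl pivalate
Product: 16 (2R)-1-{(2R)-2-[(1S)-1-hydroxybut-3-en-1-yl]oxiran-2-yl}-5-[(4-methoxybenzyl)oxy]pent-3-yn-2-yl pivalate
Conditions: Ti(OiPr)4 (20 mol%), L-(+)-DIPT (25 mol%), t-BuOOH, 4 Å MS, CH2Cl2, −20 °C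
Reagents that add atoms: tert-butyl hydroperoxide, CC(C)(C)OO
Why: Sharpless asymmetric epoxidation of a secondary allylic alcohol, for which L-(+)-DIPT is matched with the (S)-carbinol and gives the erythro epoxide, sets (R)-C4 while the homoallylic vinyl group and the minor C3 epimer are left untouched.

Step 10
Reactants: 16 (2R)-1-{(2R)-2-[(1S)-1-hydroxybut-3-en-1-yl]oxiran-2-yl}-5-[(4-methoxybenzyl)oxy]pent-3-yn-2-yl pivalate
Product: 17 (4R,6R,7S)-6-[(benzoyloxy)methyl]-6,7-dihydroxy-1-[(4-methoxybenzyl)oxy]dec-9-en-2-yn-4-yl pivalate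
Conditions: Ti(OiPr)4 (1.5 equiv), PhCO2H (1.6 equiv), CH2Cl2, rt
Reagents that add atoms: benzoic acid, OC(=O)c1ccccc1
Why: Sharpless titanium-mediated opening of a 2,3-epoxy alcohol at its unsubstituted C-3 terminus (C15) without base (so no Payne rearrangement) leaves the C4–O bond and its configuration intact.

Step 11
Reactants: 17 (4R,6R,7S)-6-[(benzoyloxy)methyl]-6,7-dihydroxy-1-[(4-methoxybenzyl)oxy]dec-9-en-2-yn-4-yl pivalate
Product: 18 (4R,6R,7S)-6,7-dihydroxy-6-(hydroxymethyl)-1-[(4-methoxybenzyl)oxy]dec-9-en-2-yn-4-yl pivalate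
Conditions: K2CO3 (0.3 equiv), MeOH, 0 °C
Reagents that add atoms: none
Why: Transesterification cleaves the primary benzoate far faster than the hindered secondary pivalate.

Step 12
Reactants: 18 (4R,6R,7S)-6,7-dihydroxy-6-(hydroxymethyl)-1-[(4-methoxybenzyl)oxy]dec-9-en-2-yn-4-yl pivalate
Product: 19 (4R,6R,7S)-1-[(4-methoxybenzyl)oxy]-6,7-bis[(triethylsilyl)oxy]-6-{[(triethylsilyl)oxy]methyl}dec-9-en-2-yn-4-yl pivalate
Conditions: TESOTf (4.5 equiv), 2,6-lutidine, CH2Cl2, −78 °C to rt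
Reagents that add atoms: triethylsilyl trifluoromethanesulfonate, CC[Si](CC)(CC)OS(=O)(=O)C(F)(F)F
Why: The silyl triflate silylates the primary, secondary and tertiary hydroxyls alike, which blocks later oxa-Michael addition of the C4 oxygen to the butenolide.

Step 13
Reactants: 19 (4R,6R,7S)-1-[(4-methoxybenzyl)oxy]-6,7-bis[(triethylsilyl)oxy]-6-{[(triethylsilyl)oxy]methyl}dec-9-en-2-yn-4-yl pivalate
Product: 20 (4R,6R,7S)-1-[(4-methoxybenzyl)oxy]-6,7-bis[(triethylsilyl)oxy]-6-{[(triethylsilyl)oxy]methyl}dec-9-en-2-yn-4-ol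
Conditions: i-Bu2AlH (2.5 equiv), CH2Cl2, −78 °C; aq. potassium sodium tartrate
Reagents that add atoms: none
Why: Reductive ester cleavage frees the propargylic C6–OH without touching silyl ethers, the PMB ether or the alkyne.

Step 14
Reactants: 20 (4R,6R,7S)-1-[(4-methoxybenzyl)oxy]-6,7-bis[(triethylsilyl)oxy]-6-{[(triethylsilyl)oxy]methyl}dec-9-en-2-yn-4-ol
Product: 22 (2Z,4R,6R,7S)-2-iodo-1-[(4-methoxybenzyl)oxy]-6,7-bis[(triethylsilyl)oxy]-6-{[(triethylsilyl)oxy]methyl}deca-2,9-dien-4-ol, via cyclic vinylalanate 21 (not isolated)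
Conditions: NaAlH2(OCH2CH2OCH3)2, THF, 0 °C; then I2, −78 to 0 °C; aq. Na2S2O3, aq. potassium sodium tartrate
Reagents that add atoms: iodine, II
Why: Hydroxyl-directed trans-hydroalumination of the propargylic alcohol puts H on C7 and Al on C11, and iodinolysis with retention gives the (Z)-vinyl iodide with iodine cis to the carbinol carbon (kept at or below 0 °C to avoid elimination of the PMB ether to an allene).

Step 15
Reactants: 22 (2Z,4R,6R,7S)-2-iodo-1-[(4-methoxybenzyl)oxy]-6,7-bis[(triethylsilyl)oxy]-6-{[(triethylsilyl)oxy]methyl}deca-2,9-dien-4-ol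
Product: 23 (5R)-3-{[(4-methoxybenzyl)oxy]methyl}-5-{(2R,3S)-2,3-bis[(triethylsilyl)oxy]-2-{[(triethylsilyl)oxy]methyl}hex-5-en-1-yl}furan-2(5H)-one
Conditions: PdCl2(PPh3)2 (5 mol%), CO (1 atm), K2CO3, THF, 40 °C
Reagents that add atoms: carbon monoxide, [C-]#[O+]
Why: Carbonylative lactonisation (oxidative addition of zerovalent palladium to the C–I bond, CO insertion, capture of the acylpalladium by the cis C6–OH) closes the butenolide and brings in C12 without metathesis, so the C1 vinyl group is tolerated.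

Step 16
Reactants: 23 (5R)-3-{[(4-methoxybenzyl)oxy]methyl}-5-{(2R,3S)-2,3-bis[(triethylsilyl)oxy]-2-{[(triethylsilyl)oxy]methyl}hex-5-en-1-yl}furan-2(5H)-one
Product: 24 (5R)-3-(hydroxymethyl)-5-{(2R,3S)-2,3-bis[(triethylsilyl)oxy]-2-{[(triethylsilyl)oxy]methyl}hex-5-en-1-yl}furan-2(5H)-one
Conditions: DDQ, CH2Cl2/aq. NaH2PO4–Na2HPO4 buffer (pH 7), 0 °C to rt
Reagents that add atoms: none
Why: Oxidative PMB cleavage under buffered conditions leaves the triethylsilyl ethers and the butenolide intact.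

Step 17
Reactants: 24 (5R)-3-(hydroxymethyl)-5-{(2R,3S)-2,3-bis[(triethylsilyl)oxy]-2-{[(triethylsilyl)oxy]methyl}hex-5-en-1-yl}furan-2(5H)-one
Product: 25 (5R)-3-(bromomethyl)-5-{(2R,3S)-2,3-bis[(triethylsilyl)oxy]-2-{[(triethylsilyl)oxy]methyl}hex-5-en-1-yl}furan-2(5H)-one
Conditions: CBr4, PPh3, 2,6-lutidine, CH2Cl2, 0 °C
Reagents that add atoms: carbon tetrabromide, BrC(Br)(Br)Br
Why: Appel bromination of the primary allylic alcohol under buffered, neutral conditions gives the allylic bromide.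

Step 18
Reactants: 26 3-methylbut-3-en-1-ol
Product: 27 3-methylbut-3-enal
Conditions: Dess–Martin periodinane, NaHCO3, CH2Cl2, 0 °C to rt; filtered and used at once as a cold CH2Cl2 solution
Reagents that add atoms: none
Why: Buffered Dess–Martin oxidation gives the β,γ-unsaturated aldehyde without isomerisation to the conjugated enal.

Step 19
Reactants: 25 (5R)-3-(bromomethyl)-5-{(2R,3S)-2,3-bis[(triethylsilyl)oxy]-2-{[(triethylsilyl)oxy]methyl}hex-5-en-1-yl}furan-2(5H)-one; 27 3-methylbut-3-enal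
Product: 29 (4R,5R)-4-[(1S)-1-hydroxy-3-methylbut-3-en-1-yl]-3-methylidene-5-{(2R,3S)-2,3-bis[(triethylsilyl)oxy]-2-{[(triethylsilyl)oxy]methyl}hex-5-en-1-yl}dihydrofuran-2(3H)-one, via allylzinc bromide 28 (not isolated)
Conditions: Zn dust, THF/sat. aq. NH4Cl 4:1, 0 °C to rt
Reagents that add atoms: none
Why: Intermolecular Barbier carbonyl allylation (γ-attack, SE2′) through a Zimmerman–Traxler chair, in which the aldehyde adds to C7 anti to the C6 side chain (trans lactone) and the ring-locked E-type allylzinc gives the anti (8S) carbinol.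

Step 20
Reactants: 29 (4R,5R)-4-[(1S)-1-hydroxy-3-methylbut-3-en-1-yl]-3-methylidene-5-{(2R,3S)-2,3-bis[(triethylsilyl)oxy]-2-{[(triethylsilyl)oxy]methyl}hex-5-en-1-yl}dihydrofuran-2(3H)-one; 30 angelic acid [(2Z)-2-methylbut-2-enoic acid]
Product: 31 (1R)-3-methyl-1-[(2R,3R)-4-methylidene-5-oxo-2-{(2R,3S)-2,3-bis[(triethylsilyl)oxy]-2-{[(triethylsilyl)oxy]methyl}hex-5-en-1-yl}oxolan-3-yl]but-3-en-1-yl (2Z)-2-methylbut-2-enoate
Conditions: PPh3, DIAD, toluene, 0 °C to rt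
Reagents that add atoms: none
Why: Mitsunobu esterification displaces the alkoxyphosphonium by angelate in an SN2 step, inverting C8 to the required (R) configuration, with no acyl activation that could isomerise angelate to tiglate.

Step 21
Reactants: 31 (1R)-3-methyl-1-[(2R,3R)-4-methylidene-5-oxo-2-{(2R,3S)-2,3-bis[(triethylsilyl)oxy]-2-{[(triethylsilyl)oxy]methyl}hex-5-en-1-yl}oxolan-3-yl]but-3-en-1-yl (2Z)-2-methylbut-2-enoate
Product: 32 (3aR,4R,6Z,9S,10R,11aR)-6-methyl-3-methylidene-2-oxo-9,10-bis[(triethylsilyl)oxy]-10-{[(triethylsilyl)oxy]methyl}-2,3,3a,4,5,8,9,10,11,11a-decahydrocyclodeca[b]furan-4-yl (2Z)-2-methylbut-2-enoate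
Conditions: second-generation Grubbs catalyst (15 mol%, two portions), toluene (0.8 mM), 90 °C
Reagents that add atoms: none
Why: Ring-closing metathesis between the C1 vinyl and C10 isopropenyl groups gives the cyclodecene, expected as the Z isomer on ring-strain grounds, while the electron-poor methylidene-lactone and angelate alkenes are not expected to compete because closure onto them would give a strained bridgehead alkene.

Step 22
Reactants: 32 (3aR,4R,6Z,9S,10R,11aR)-6-methyl-3-methylidene-2-oxo-9,10-bis[(triethylsilyl)oxy]-10-{[(triethylsilyl)oxy]methyl}-2,3,3a,4,5,8,9,10,11,11a-decahydrocyclodeca[b]furan-4-yl (2Z)-2-methylbut-2-enoate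
Product: 33 (3aR,4R,6Z,9S,10R,11aR)-9,10-dihydroxy-10-(hydroxymethyl)-6-methyl-3-methylidene-2-oxo-2,3,3a,4,5,8,9,10,11,11a-decahydrocyclodeca[b]furan-4-yl (2Z)-2-methylbut-2-enoate
Conditions: HF·pyridine, pyridine, THF, 0 °C to rt
Reagents that add atoms: none
Why: Fluoride-mediated desilylation under buffered conditions spares the methylidene lactone and the angelate, and is done before the acid-sensitive epoxide exists.

Step 23
Reactants: 33 (3aR,4R,6Z,9S,10R,11aR)-9,10-dihydroxy-10-(hydroxymethyl)-6-methyl-3-methylidene-2-oxo-2,3,3a,4,5,8,9,10,11,11a-decahydrocyclodeca[b]furan-4-yl (2Z)-2-methylbut-2-enoate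
Product: 34 (3aS,4R,6S,7R,9S,10R,11aR)-6,7-epoxy-9,10-dihydroxy-10-(hydroxymethyl)-6-methyl-3-methylidene-2-oxododecahydrocyclodeca[b]furan-4-yl (2Z)-2-methylbut-2-enoate (CNP0307250.1)
Conditions: VO(acac)2 (10 mol%), t-BuOOH (1.3 equiv), CH2Cl2, 0 °C; aq. Na2S2O3
Reagents that add atoms: tert-butyl hydroperoxide, CC(C)(C)OO
Why: Homoallylic-hydroxyl-directed vanadium epoxidation, in which the C3–O–vanadium peroxide reaches only the electron-rich C1=C10 alkene and should deliver oxygen to the face cis to C3–OH, gives the (1R,10S) cis-epoxide while the electron-poor alkenes stay untouched.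

## Compound list

1 | prop-2-yn-1-ol | C#CCO | starting material
2 | 4-methoxybenzyl chloride | COc1ccc(CCl)cc1 | starting material
3 | 1-methoxy-4-[(prop-2-yn-1-yloxy)methyl]benzene | C#CCOCc1ccc(OC)cc1 | intermediate
4 | pent-4-enoyl chloride | C=CCCC(Cl)=O | starting material
5 | N,O-dimethylhydroxylamine hydrochloride | CNOC.Cl | starting material
6 | N-methoxy-N-methylpent-4-enamide | C=CCCC(=O)N(C)OC | intermediate
7 | {3-[(4-methoxybenzyl)oxy]prop-1-yn-1-yl}lithium | [Li]C#CCOCc1ccc(OC)cc1 | intermediate (not isolated)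
8 | 1-[(4-methoxybenzyl)oxy]oct-7-en-2-yn-4-one | C=CCCC(=O)C#CCOCc1ccc(OC)cc1 | intermediate
9 | (4R)-1-[(4-methoxybenzyl)oxy]oct-7-en-2-yn-4-ol | C=CCC[C@@H](O)C#CCOCc1ccc(OC)cc1 | intermediate
10 | (4R)-1-[(4-methoxybenzyl)oxy]oct-7-en-2-yn-4-yl pivalate | C=CCC[C@@H](OC(=O)C(C)(C)C)C#CCOCc1ccc(OC)cc1 | intermediate
11 | (4R)-7,8-dihydroxy-1-[(4-methoxybenzyl)oxy]oct-2-yn-4-yl pivalate (C7 epimers) | OCC(O)CC[C@@H](OC(=O)C(C)(C)C)C#CCOCc1ccc(OC)cc1 | intermediate (not isolated)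
12 | (4R)-1-[(4-methoxybenzyl)oxy]-7-oxohept-2-yn-4-yl pivalate | O=CCC[C@@H](OC(=O)C(C)(C)C)C#CCOCc1ccc(OC)cc1 | intermediate
13 | (4R)-1-[(4-methoxybenzyl)oxy]-6-methylidene-7-oxohept-2-yn-4-yl pivalate | C=C(C=O)C[C@@H](OC(=O)C(C)(C)C)C#CCOCc1ccc(OC)cc1 | intermediate
14 | O-diisopinocampheylborinate of 15 | C=CC[C@H](OB([C@@H]1C[C@@H]2C[C@H]([C@H]1C)C2(C)C)[C@@H]1C[C@@H]2C[C@H]([C@H]1C)C2(C)C)C(=C)C[C@@H](OC(=O)C(C)(C)C)C#CCOCc1ccc(OC)cc1 | intermediate (not isolated)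
15 | (4R,7S)-7-hydroxy-1-[(4-methoxybenzyl)oxy]-6-methylidenedec-9-en-2-yn-4-yl pivalate | C=CC[C@H](O)C(=C)C[C@@H](OC(=O)C(C)(C)C)C#CCOCc1ccc(OC)cc1 | intermediate
16 | (2R)-1-{(2R)-2-[(1S)-1-hydroxybut-3-en-1-yl]oxiran-2-yl}-5-[(4-methoxybenzyl)oxy]pent-3-yn-2-yl pivalate | C=CC[C@H](O)[C@]1(CO1)C[C@@H](OC(=O)C(C)(C)C)C#CCOCc1ccc(OC)cc1 | intermediate
17 | (4R,6R,7S)-6-[(benzoyloxy)methyl]-6,7-dihydroxy-1-[(4-methoxybenzyl)oxy]dec-9-en-2-yn-4-yl pivalate | C=CC[C@H](O)[C@](O)(COC(=O)c1ccccc1)C[C@@H](OC(=O)C(C)(C)C)C#CCOCc1ccc(OC)cc1 | intermediate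
18 | (4R,6R,7S)-6,7-dihydroxy-6-(hydroxymethyl)-1-[(4-methoxybenzyl)oxy]dec-9-en-2-yn-4-yl pivalate | C=CC[C@H](O)[C@](O)(CO)C[C@@H](OC(=O)C(C)(C)C)C#CCOCc1ccc(OC)cc1 | intermediate
19 | (4R,6R,7S)-1-[(4-methoxybenzyl)oxy]-6,7-bis[(triethylsilyl)oxy]-6-{[(triethylsilyl)oxy]methyl}dec-9-en-2-yn-4-yl pivalate | C=CC[C@H](O[Si](CC)(CC)CC)[C@](O[Si](CC)(CC)CC)(CO[Si](CC)(CC)CC)C[C@@H](OC(=O)C(C)(C)C)C#CCOCc1ccc(OC)cc1 | intermediate
20 | (4R,6R,7S)-1-[(4-methoxybenzyl)oxy]-6,7-bis[(triethylsilyl)oxy]-6-{[(triethylsilyl)oxy]methyl}dec-9-en-2-yn-4-ol | C=CC[C@H](O[Si](CC)(CC)CC)[C@](O[Si](CC)(CC)CC)(CO[Si](CC)(CC)CC)C[C@@H](O)C#CCOCc1ccc(OC)cc1 | intermediate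
21 | sodium 2,2-bis(2-methoxyethoxy)-2,5-dihydro-1,2-oxaluminol-2-uide formed from 20 (Al on C11, O on C6) | C=CC[C@H](O[Si](CC)(CC)CC)[C@](O[Si](CC)(CC)CC)(CO[Si](CC)(CC)CC)C[C@H]1O[Al-](OCCOC)(OCCOC)C(COCc2ccc(OC)cc2)=C1.[Na+] | intermediate (not isolated)
22 | (2Z,4R,6R,7S)-2-iodo-1-[(4-methoxybenzyl)oxy]-6,7-bis[(triethylsilyl)oxy]-6-{[(triethylsilyl)oxy]methyl}deca-2,9-dien-4-ol | C=CC[C@H](O[Si](CC)(CC)CC)[C@](O[Si](CC)(CC)CC)(CO[Si](CC)(CC)CC)C[C@@H](O)/C=C(\I)COCc1ccc(OC)cc1 | intermediate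
23 | (5R)-3-{[(4-methoxybenzyl)oxy]methyl}-5-{(2R,3S)-2,3-bis[(triethylsilyl)oxy]-2-{[(triethylsilyl)oxy]methyl}hex-5-en-1-yl}furan-2(5H)-one | C=CC[C@H](O[Si](CC)(CC)CC)[C@](O[Si](CC)(CC)CC)(CO[Si](CC)(CC)CC)C[C@H]1OC(=O)C(COCc2ccc(OC)cc2)=C1 | intermediate
24 | (5R)-3-(hydroxymethyl)-5-{(2R,3S)-2,3-bis[(triethylsilyl)oxy]-2-{[(triethylsilyl)oxy]methyl}hex-5-en-1-yl}furan-2(5H)-one | C=CC[C@H](O[Si](CC)(CC)CC)[C@](O[Si](CC)(CC)CC)(CO[Si](CC)(CC)CC)C[C@H]1OC(=O)C(CO)=C1 | intermediate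
25 | (5R)-3-(bromomethyl)-5-{(2R,3S)-2,3-bis[(triethylsilyl)oxy]-2-{[(triethylsilyl)oxy]methyl}hex-5-en-1-yl}furan-2(5H)-one | C=CC[C@H](O[Si](CC)(CC)CC)[C@](O[Si](CC)(CC)CC)(CO[Si](CC)(CC)CC)C[C@H]1OC(=O)C(CBr)=C1 | intermediate
26 | 3-methylbut-3-en-1-ol | CC(=C)CCO | starting material
27 | 3-methylbut-3-enal | CC(=C)CC=O | intermediate
28 | allylzinc bromide from 25 | C=CC[C@H](O[Si](CC)(CC)CC)[C@](O[Si](CC)(CC)CC)(CO[Si](CC)(CC)CC)C[C@H]1OC(=O)C(C[Zn]Br)=C1 | intermediate (not isolated)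
29 | (4R,5R)-4-[(1S)-1-hydroxy-3-methylbut-3-en-1-yl]-3-methylidene-5-{(2R,3S)-2,3-bis[(triethylsilyl)oxy]-2-{[(triethylsilyl)oxy]methyl}hex-5-en-1-yl}dihydrofuran-2(3H)-one | C=C1C(=O)O[C@H](C[C@@](O[Si](CC)(CC)CC)(CO[Si](CC)(CC)CC)[C@H](CC=C)O[Si](CC)(CC)CC)[C@H]1[C@@H](O)CC(C)=C | intermediate
30 | angelic acid, (2Z)-2-methylbut-2-enoic acid | C/C=C(/C)C(=O)O | starting material
31 | (1R)-3-methyl-1-[(2R,3R)-4-methylidene-5-oxo-2-{(2R,3S)-2,3-bis[(triethylsilyl)oxy]-2-{[(triethylsilyl)oxy]methyl}hex-5-en-1-yl}oxolan-3-yl]but-3-en-1-yl (2Z)-2-methylbut-2-enoate | C=C1C(=O)O[C@H](C[C@@](O[Si](CC)(CC)CC)(CO[Si](CC)(CC)CC)[C@H](CC=C)O[Si](CC)(CC)CC)[C@H]1[C@H](OC(=O)/C(C)=C\C)CC(C)=C | intermediate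
32 | (3aR,4R,6Z,9S,10R,11aR)-6-methyl-3-methylidene-2-oxo-9,10-bis[(triethylsilyl)oxy]-10-{[(triethylsilyl)oxy]methyl}-2,3,3a,4,5,8,9,10,11,11a-decahydrocyclodeca[b]furan-4-yl (2Z)-2-methylbut-2-enoate | C=C1C(=O)O[C@@H]2C[C@@](O[Si](CC)(CC)CC)(CO[Si](CC)(CC)CC)[C@@H](O[Si](CC)(CC)CC)C/C=C(C)\C[C@@H](OC(=O)/C(C)=C\C)[C@@H]12 | intermediate
33 | (3aR,4R,6Z,9S,10R,11aR)-9,10-dihydroxy-10-(hydroxymethyl)-6-methyl-3-methylidene-2-oxo-2,3,3a,4,5,8,9,10,11,11a-decahydrocyclodeca[b]furan-4-yl (2Z)-2-methylbut-2-enoate | C=C1C(=O)O[C@@H]2C[C@@](O)(CO)[C@@H](O)C/C=C(C)\C[C@@H](OC(=O)/C(C)=C\C)[C@@H]12 | intermediate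
34 | CNP0307250.1, (3aS,4R,6S,7R,9S,10R,11aR)-6,7-epoxy-9,10-dihydroxy-10-(hydroxymethyl)-6-methyl-3-methylidene-2-oxododecahydrocyclodeca[b]furan-4-yl (2Z)-2-methylbut-2-enoate | C=C1C(=O)O[C@@H]2C[C@@](O)(CO)[C@@H](O)C[C@H]3O[C@@]3(C)C[C@@H](OC(=O)/C(C)=C\C)[C@@H]12 | target

## Step count and risks

Total steps: 23. Longest linear sequence: 21 (step 1 or 2, then steps 3–17 and 19–23).

**Step 20 (Mitsunobu angeloylation with inversion).** The carbinol is hindered and can eliminate to a conjugated diene. The fallback sets out from 29 and comes back at 31. A Mitsunobu reaction with the smaller and more acidic chloroacetic acid (PPh3, DIAD, toluene, 0 °C) gives the inverted (1R)-chloroacetate of 29 F1. Thiourea and NaHCO3 in EtOH/THF then remove the chloroacetyl group to give the (1R)-epimer of alcohol 29 F2. Acylation with retention by the preformed (2Z)-2-methylbut-2-enoic 2,4,6-trichlorobenzoic anhydride F3 (from 30, 2,4,6-trichlorobenzoyl chloride and Et3N), in toluene at 80 °C without DMAP, gives 31 without isomerisation to the tiglate.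

**Step 21 (ring-closing metathesis to the 10-membered ring).** Oligomerisation, the E isomer or no closure are possible. The fallback sets out from 29 and comes back at 32 by changing the order of ring closure and ester installation. The less encumbered free alcohol 29 is cyclised first (second-generation Grubbs catalyst, toluene, high dilution, 90 °C) to the macrocyclic (4S)-alcohol F4. The Mitsunobu reaction with 30 is then run on the ring to invert C8 and give 32.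

**Step 23 (directed epoxidation).** Wrong-face delivery, triol chelation of vanadium, or transannular opening of the epoxide by the C4 hydroxyl are possible. The fallback sets out from 32 and comes back at 34. The silyl-protected macrocycle is epoxidised with dimethyldioxirane (acetone/CH2Cl2, −20 to 0 °C; neutral, face chosen by approach control on the shielded ring) to the tris(triethylsilyl) ether of the target F5. The silyl groups are then removed with pyridine-buffered HF·pyridine at 0 °C to give 34.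

## Further compounds

F1 | step 20 | (1R)-3-methyl-1-[(2R,3R)-4-methylidene-5-oxo-2-{(2R,3S)-2,3-bis[(triethylsilyl)oxy]-2-{[(triethylsilyl)oxy]methyl}hex-5-en-1-yl}oxolan-3-yl]but-3-en-1-yl chloroacetate | C=C1C(=O)O[C@H](C[C@@](O[Si](CC)(CC)CC)(CO[Si](CC)(CC)CC)[C@H](CC=C)O[Si](CC)(CC)CC)[C@H]1[C@H](OC(=O)CCl)CC(C)=C
F2 | step 20 | (4R,5R)-4-[(1R)-1-hydroxy-3-methylbut-3-en-1-yl]-3-methylidene-5-{(2R,3S)-2,3-bis[(triethylsilyl)oxy]-2-{[(triethylsilyl)oxy]methyl}hex-5-en-1-yl}dihydrofuran-2(3H)-one | C=C1C(=O)O[C@H](C[C@@](O[Si](CC)(CC)CC)(CO[Si](CC)(CC)CC)[C@H](CC=C)O[Si](CC)(CC)CC)[C@H]1[C@H](O)CC(C)=C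
F3 | step 20 | (2Z)-2-methylbut-2-enoic 2,4,6-trichlorobenzoic anhydride | C/C=C(/C)C(=O)OC(=O)c1c(Cl)cc(Cl)cc1Cl
F4 | step 21 | (3aR,4S,6Z,9S,10R,11aR)-4-hydroxy-6-methyl-3-methylidene-9,10-bis[(triethylsilyl)oxy]-10-{[(triethylsilyl)oxy]methyl}-3a,4,5,8,9,10,11,11a-octahydrocyclodeca[b]furan-2(3H)-one | C=C1C(=O)O[C@@H]2C[C@@](O[Si](CC)(CC)CC)(CO[Si](CC)(CC)CC)[C@@H](O[Si](CC)(CC)CC)C/C=C(C)\C[C@H](O)[C@@H]12
F5 | step 23 | 9,10,10a-tris-O-triethylsilyl ether of the target (C3, C4 and C15 oxygens silylated) | C=C1C(=O)O[C@@H]2C[C@@](O[Si](CC)(CC)CC)(CO[Si](CC)(CC)CC)[C@@H](O[Si](CC)(CC)CC)C[C@H]3O[C@@]3(C)C[C@@H](OC(=O)/C(C)=C\C)[C@@H]12
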